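**Plan**

1. Locants follow germacrane numbering of the target: C1 ketone, C4–C5 epoxide (methyl on C4), C6 lactone carbinol, C7=C11 butenolide alkene, C8 tiglate carbinol, C10=C14 methylidene, C12 lactone carbonyl, C13 acetoxymethyl carbon.
2. Retrosynthesis: the esters at O8 and O13 and the C1 ketone are late adjustments. The butenolide is then cut at C11–C12, C12–O and C6–C7 into CO, a C7≡C11 alkyne and a C6 aldehyde; because C6–C7 is also a bond of the ten-membered ring, this opens the carbocycle to acyclic epoxy ynal 17. Compound 17 is cut at C1–C10 into bromoalkene 9 and aldehyde 14, and 9 at C8–C9.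
3. Enabling feature: the ring atoms O–C12–C11=C7–C6 are a formal [2+2+1] of alkyne, aldehyde and CO, and the alkyne carbon that must join C6 (C7) is the one carrying the chain C8–C9–C10–C1–C2–C3–C4–C5 back to C6. One nickel-mediated alkyne–aldehyde coupling with carbonylation should therefore close the carbocycle (exo at C7) and the lactone together.
4. Forward order: fragment 9 (steps 1–5) and fragment 14 (steps 6–8) are joined at C1–C10 (step 9); step 12 forms both rings; C1 oxidation and the two acylations follow.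
5. Stereochemistry: C4/C5 from Sharpless epoxidation of geraniol with D-(−)-diethyl tartrate; C8 from Noyori transfer hydrogenation of ynone 7; C6 in the key step under control of the adjacent epoxide; tiglate geometry from tigloyl chloride.

Key step: step 12

Remark: the C1 carbinol of 15–20 is carried as an epimer mixture and written without configuration, because C1 ends as the ketone.
Abbreviations: TBS = tert-butyldimethylsilyl; TES = triethylsilyl; DMP = Dess–Martin periodinane; IPr = 1,3-bis(2,6-diisopropylphenyl)imidazol-2-ylidene; cod = cycloocta-1,5-diene.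

**Route**

Step 1
Reactants: 1 tert-butyldimethyl(prop-2-yn-1-yloxy)silane
Product: 4 4-[(tert-butyldimethylsilyl)oxy]but-2-ynal, via lithium acetylide 2 (not isolated), via lithium hemiaminal alkoxide 3 (not isolated)
Conditions: n-BuLi, THF, −78 °C; DMF, −78 to 0 °C; inverse quench into cold aq. KH2PO4
Reagents that add atoms: N,N-dimethylformamide, CN(C)C=O
Why: Formylation of a lithium acetylide with DMF; the buffered inverse quench should release the ynal before dimethylamine can add to it.

Step 2
Reactants: 4 4-[(tert-butyldimethylsilyl)oxy]but-2-ynal; 5 2,3-dibromoprop-1-ene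
Product: 6 rac-6-bromo-1-[(tert-butyldimethylsilyl)oxy]hept-6-en-2-yn-4-ol
Conditions: Zn dust, THF/sat. aq. NH4Cl, 0 °C to rt
Reagents that add atoms: none
Why: Barbier allylation, in which zinc inserts into the allylic C–Br bond only and the allylzinc adds 1,2 to the ynal; the carbinol is racemic and is corrected in steps 3 and 4.

Step 3
Reactants: 6 rac-6-bromo-1-[(tert-butyldimethylsilyl)oxy]hept-6-en-2-yn-4-ol
Product: 7 6-bromo-1-[(tert-butyldimethylsilyl)oxy]hept-6-en-2-yn-4-one
Conditions: DMP, CH2Cl2, 0 °C; crude product used directly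
Reagents that add atoms: none
Why: Dess–Martin oxidation of a propargylic alcohol under neutral conditions, chosen so that the skipped ynone is not exposed to base.

Step 4
Reactants: 7 6-bromo-1-[(tert-butyldimethylsilyl)oxy]hept-6-en-2-yn-4-one
Product: 8 (4S)-6-bromo-1-[(tert-butyldimethylsilyl)oxy]hept-6-en-2-yn-4-ol
Conditions: Ru[(S,S)-TsDPEN](p-cymene) (1 mol%), i-PrOH, rt
Reagents that add atoms: none
Why: Noyori asymmetric transfer hydrogenation of an alkynyl ketone; the (S,S)-catalyst distinguishes the alkynyl from the alkyl flank and should give the 4S carbinol (C8 of the target), by analogy with alkynyl methyl ketones.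

Step 5
Reactants: 8 (4S)-6-bromo-1-[(tert-butyldimethylsilyl)oxy]hept-6-en-2-yn-4-ol
Product: 9 (4S)-6-bromo-1,4-bis[(tert-butyldimethylsilyl)oxy]hept-6-en-2-yne
Conditions: TBSCl, imidazole, DMF, rt
Reagents that add atoms: tert-butyldimethylsilyl chloride, CC(C)(C)[Si](C)(C)Cl
Why: Standard silylation; a silyl ether is a non-ionisable propargylic substituent, which the nickel step needs.

Step 6
Reactants: 10 geraniol
Product: 11 [(2R,3R)-3-methyl-3-(4-methylpent-3-en-1-yl)oxiran-2-yl]methanol
Conditions: Ti(OiPr)4 (10 mol%), D-(−)-diethyl tartrate (12 mol%), t-BuOOH, 4 Å MS, CH2Cl2, −20 °C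
Reagents that add atoms: tert-butyl hydroperoxide, CC(C)(C)OO
Why: Sharpless asymmetric epoxidation; the allylic hydroxyl directs oxygen to the 2,3-alkene only, and the D-(−)-tartrate sets both epoxide carbons as 2R,3R (C5 and C4 of the target).

Step 7
Reactants: 11 [(2R,3R)-3-methyl-3-(4-methylpent-3-en-1-yl)oxiran-2-yl]methanol
Product: 12 triethyl{[(2R,3R)-3-methyl-3-(4-methylpent-3-en-1-yl)oxiran-2-yl]methoxy}silane
Conditions: TESCl, imidazole, CH2Cl2, 0 °C
Reagents that add atoms: chlorotriethylsilane, CC[Si](Cl)(CC)CC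
Why: Silylation of the primary alcohol under non-acidic conditions that leave the epoxide untouched.

Step 8
Reactants: 12 triethyl{[(2R,3R)-3-methyl-3-(4-methylpent-3-en-1-yl)oxiran-2-yl]methoxy}silane
Product: 14 3-[(2R,3R)-2-methyl-3-{[(triethylsilyl)oxy]methyl}oxiran-2-yl]propanal, via ozonide 13 (not isolated)
Conditions: O3, CH2Cl2, −78 °C; then PPh3, −78 °C to rt
Reagents that add atoms: ozone, [O-][O+]=O
Why: Ozonolysis with reductive work-up cleaves the only alkene and leaves the epoxide and silyl ether intact.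

Step 9
Reactants: 9 (4S)-6-bromo-1,4-bis[(tert-butyldimethylsilyl)oxy]hept-6-en-2-yne; 14 3-[(2R,3R)-2-methyl-3-{[(triethylsilyl)oxy]methyl}oxiran-2-yl]propanal
Product: 15 (3RS,6S)-6,9-bis[(tert-butyldimethylsilyl)oxy]-4-methylidene-1-[(2R,3R)-2-methyl-3-{[(triethylsilyl)oxy]methyl}oxiran-2-yl]non-7-yn-3-ol
Conditions: CrCl2 (4 equiv), NiCl2 (2 mol%), DMSO, rt
Reagents that add atoms: none
Why: Nozaki–Hiyama–Kishi coupling, in which the alkenyl bromide is transferred to chromium and adds to the aldehyde only; the C1 carbinol forms as an epimer mixture that converges at the later oxidation.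

Step 10
Reactants: 15 (3RS,6S)-6,9-bis[(tert-butyldimethylsilyl)oxy]-4-methylidene-1-[(2R,3R)-2-methyl-3-{[(triethylsilyl)oxy]methyl}oxiran-2-yl]non-7-yn-3-ol
Product: 16 3-O-triethylsilyl ether of 15
Conditions: TESCl, imidazole, DMAP (cat.), CH2Cl2, 0 °C
Reagents that add atoms: chlorotriethylsilane, CC[Si](Cl)(CC)CC
Why: Immediate silylation caps the γ,δ-epoxy alcohol before it can cyclise and gives a group that can later be removed ahead of the TBS ethers.

Step 11
Reactants: 16 3-O-triethylsilyl ether of 15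
Product: 17 (2S,3R)-3-[(3RS,6S)-6,9-bis[(tert-butyldimethylsilyl)oxy]-4-methylidene-3-[(triethylsilyl)oxy]non-7-yn-1-yl]-3-methyloxirane-2-carbaldehyde
Conditions: (COCl)2, DMSO, CH2Cl2, −78 to −40 °C; then Et3N, −78 to 0 °C
Reagents that add atoms: none
Why: Under Swern conditions a primary TES ether is cleaved and oxidised directly while secondary TES and TBS ethers persist (oxidative desilylation), which gives the epoxy aldehyde in one step.

Step 12
Reactants: 17 (2S,3R)-3-[(3RS,6S)-6,9-bis[(tert-butyldimethylsilyl)oxy]-4-methylidene-3-[(triethylsilyl)oxy]non-7-yn-1-yl]-3-methyloxirane-2-carbaldehyde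
Product: 19 (4R,5R,6S,8S)-8,13-bis[(tert-butyldimethylsilyl)oxy]-4,5-epoxy-1-[(triethylsilyl)oxy]germacra-7(11),10(14)-dien-12,6-olide (1-epimers), via oxanickelacyclopentene 18 (not isolated)
Conditions: Ni(cod)2 (1.2 equiv), IPr (1.2 equiv), toluene, 25 °C, 17 added by syringe pump over 12 h (final 2 mM); then CO (1 atm), 25 °C
Reagents that add atoms: carbon monoxide, [C-]#[O+]
Why: Proposed new method: zerovalent nickel–IPr binds the C7≡C11 alkyne and the C6 aldehyde of 17 and couples them oxidatively to oxanickelacyclopentene 18 (C6–C7 bond); CO then inserts into the Ni–C11 bond and C12–O reductive elimination releases the butenolide, a hetero-Pauson–Khand-type [2+2+1] run as a macrocyclisation. The closest known reaction types are the nickel–carbene reductive macrocyclisation of ynals (same oxidative cyclisation, trapped by a silane, for rings of twelve or more atoms) and the stoichiometric carbonylation of alkyne–aldehyde oxanickelacycles to butenolides; the ten-membered ring size and the CO trap in a macrocyclic setting are the untested elements. The ten-membered carbocycle closes in the exo mode at C7, the regiochemistry that bulky IPr should favour because the smaller CH2OTBS-bearing C11 ends up next to nickel, and the lactone closes by CO insertion and C–O reductive elimination within the five-membered metallacycle. The only new stereocentre, C6, is controlled by the adjacent epoxide: C7 should add anti to the C5–O bond while the nickel-bound aldehyde oxygen turns away from the C4 methyl group that is cis to the aldehyde, which corresponds to 6S. The step needs exo over endo (eleven-membered) closure, cyclisation over oligomerisation and survival of the epoxide; the rigid trans-epoxide turn, silyl ethers in place of ionisable propargylic esters, and slow addition at high dilution are meant to secure these.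

Step 13
Reactants: 19 (4R,5R,6S,8S)-8,13-bis[(tert-butyldimethylsilyl)oxy]-4,5-epoxy-1-[(triethylsilyl)oxy]germacra-7(11),10(14)-dien-12,6-olide (1-epimers)
Product: 20 (4R,5R,6S,8S)-8,13-bis[(tert-butyldimethylsilyl)oxy]-4,5-epoxy-1-hydroxygermacra-7(11),10(14)-dien-12,6-olide (1-epimers)
Conditions: HF·pyridine, pyridine, THF, 0 °C
Reagents that add atoms: none
Why: Graded silyl ether cleavage; buffered HF·pyridine should remove the secondary TES ether faster than either TBS ether and is mild enough for the epoxide.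

Step 14
Reactants: 20 (4R,5R,6S,8S)-8,13-bis[(tert-butyldimethylsilyl)oxy]-4,5-epoxy-1-hydroxygermacra-7(11),10(14)-dien-12,6-olide (1-epimers)
Product: 21 (4R,5R,6S,8S)-8,13-bis[(tert-butyldimethylsilyl)oxy]-4,5-epoxy-1-oxogermacra-7(11),10(14)-dien-12,6-olide
Conditions: DMP, pyridine, CH2Cl2, 0 °C
Reagents that add atoms: none
Why: Dess–Martin oxidation of the allylic alcohol to the α-methylene ketone; both C1 epimers converge to one compound.

Step 15
Reactants: 21 (4R,5R,6S,8S)-8,13-bis[(tert-butyldimethylsilyl)oxy]-4,5-epoxy-1-oxogermacra-7(11),10(14)-dien-12,6-olide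
Product: 22 (4R,5R,6S,8S)-4,5-epoxy-8,13-dihydroxy-1-oxogermacra-7(11),10(14)-dien-12,6-olide
Conditions: HF·pyridine (excess), pyridine, THF, 0 °C to rt
Reagents that add atoms: none
Why: Fluoride-mediated desilylation under mildly acidic conditions, which avoids alkoxide-induced lactone migration to O8 or epoxide opening.

Step 16
Reactants: 22 (4R,5R,6S,8S)-4,5-epoxy-8,13-dihydroxy-1-oxogermacra-7(11),10(14)-dien-12,6-olide
Product: 23 (4R,5R,6S,8S)-13-acetoxy-4,5-epoxy-8-hydroxy-1-oxogermacra-7(11),10(14)-dien-12,6-olide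
Conditions: AcCl (1.1 equiv), 2,4,6-collidine, CH2Cl2, −78 °C
Reagents that add atoms: acetyl chloride, CC(Cl)=O
Why: Selective acetylation; acetyl chloride with collidine at low temperature should acylate the primary allylic alcohol and leave the hindered secondary C8 alcohol.

Step 17
Reactants: 23 (4R,5R,6S,8S)-13-acetoxy-4,5-epoxy-8-hydroxy-1-oxogermacra-7(11),10(14)-dien-12,6-olide
Product: 24 (4R,5R,6S,8S)-13-acetoxy-4,5-epoxy-1-oxo-8-[(E)-2-methylbut-2-enoyloxy]germacra-7(11),10(14)-dien-12,6-olide (CNP0225286.1)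
Conditions: tigloyl chloride, pyridine, DMAP (cat.), CH2Cl2, 0 °C
Reagents that add atoms: tigloyl chloride, ClC(=O)/C(C)=C/C
Why: DMAP-catalysed acylation of the remaining secondary alcohol with the E-configured acid chloride; the tiglate geometry is retained and the low temperature should let acylation outrun lactone migration to O8.

**Compound list**

1 | tert-butyldimethyl(prop-2-yn-1-yloxy)silane | C#CCO[Si](C)(C)C(C)(C)C | starting material
2 | {3-[(tert-butyldimethylsilyl)oxy]prop-1-yn-1-yl}lithium | [Li]C#CCO[Si](C)(C)C(C)(C)C | intermediate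
3 | lithium 4-[(tert-butyldimethylsilyl)oxy]-1-(dimethylamino)but-2-yn-1-olate | [Li]OC(N(C)C)C#CCO[Si](C)(C)C(C)(C)C | intermediate
4 | 4-[(tert-butyldimethylsilyl)oxy]but-2-ynal | O=CC#CCO[Si](C)(C)C(C)(C)C | intermediate
5 | 2,3-dibromoprop-1-ene | C=C(Br)CBr | starting material
6 | rac-6-bromo-1-[(tert-butyldimethylsilyl)oxy]hept-6-en-2-yn-4-ol | C=C(Br)CC(O)C#CCO[Si](C)(C)C(C)(C)C | intermediate
7 | 6-bromo-1-[(tert-butyldimethylsilyl)oxy]hept-6-en-2-yn-4-one | C=C(Br)CC(=O)C#CCO[Si](C)(C)C(C)(C)C | intermediate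
8 | (4S)-6-bromo-1-[(tert-butyldimethylsilyl)oxy]hept-6-en-2-yn-4-ol | C=C(Br)C[C@H](O)C#CCO[Si](C)(C)C(C)(C)C | intermediate
9 | (4S)-6-bromo-1,4-bis[(tert-butyldimethylsilyl)oxy]hept-6-en-2-yne | C=C(Br)C[C@H](O[Si](C)(C)C(C)(C)C)C#CCO[Si](C)(C)C(C)(C)C | intermediate
10 | geraniol, (2E)-3,7-dimethylocta-2,6-dien-1-ol | CC(C)=CCC/C(C)=C/CO | starting material
11 | [(2R,3R)-3-methyl-3-(4-methylpent-3-en-1-yl)oxiran-2-yl]methanol | OC[C@H]1O[C@]1(C)CCC=C(C)C | intermediate
12 | triethyl{[(2R,3R)-3-methyl-3-(4-methylpent-3-en-1-yl)oxiran-2-yl]methoxy}silane | CC[Si](CC)(CC)OC[C@H]1O[C@]1(C)CCC=C(C)C | intermediate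
13 | 3,3-dimethyl-5-{2-[(2R,3R)-2-methyl-3-{[(triethylsilyl)oxy]methyl}oxiran-2-yl]ethyl}-1,2,4-trioxolane (ozonide) | CC[Si](CC)(CC)OC[C@H]1O[C@]1(C)CCC1OOC(C)(C)O1 | intermediate
14 | 3-[(2R,3R)-2-methyl-3-{[(triethylsilyl)oxy]methyl}oxiran-2-yl]propanal | CC[Si](CC)(CC)OC[C@H]1O[C@]1(C)CCC=O | intermediate
15 | (3RS,6S)-6,9-bis[(tert-butyldimethylsilyl)oxy]-4-methylidene-1-[(2R,3R)-2-methyl-3-{[(triethylsilyl)oxy]methyl}oxiran-2-yl]non-7-yn-3-ol | C=C(C[C@H](O[Si](C)(C)C(C)(C)C)C#CCO[Si](C)(C)C(C)(C)C)C(O)CC[C@@]1(C)O[C@@H]1CO[Si](CC)(CC)CC | intermediate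
16 | 3-O-triethylsilyl ether of 15 | C=C(C[C@H](O[Si](C)(C)C(C)(C)C)C#CCO[Si](C)(C)C(C)(C)C)C(O[Si](CC)(CC)CC)CC[C@@]1(C)O[C@@H]1CO[Si](CC)(CC)CC | intermediate
17 | (2S,3R)-3-[(3RS,6S)-6,9-bis[(tert-butyldimethylsilyl)oxy]-4-methylidene-3-[(triethylsilyl)oxy]non-7-yn-1-yl]-3-methyloxirane-2-carbaldehyde | C=C(C[C@H](O[Si](C)(C)C(C)(C)C)C#CCO[Si](C)(C)C(C)(C)C)C(O[Si](CC)(CC)CC)CC[C@@]1(C)O[C@@H]1C=O | intermediate
18 | oxanickelacyclopentene: (IPr)Ni bound to O6 and C11 of the ten-membered ring formed by C6–C7 coupling | C=C1C[C@H](O[Si](C)(C)C(C)(C)C)C2=C(CO[Si](C)(C)C(C)(C)C)[Ni](=C3N(c4c(C(C)C)cccc4C(C)C)C=CN3c3c(C(C)C)cccc3C(C)C)O[C@@H]2[C@H]2O[C@]2(C)CCC1O[Si](CC)(CC)CC | intermediate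
19 | (4R,5R,6S,8S)-8,13-bis[(tert-butyldimethylsilyl)oxy]-4,5-epoxy-1-[(triethylsilyl)oxy]germacra-7(11),10(14)-dien-12,6-olide (1-epimers) | C=C1C[C@H](O[Si](C)(C)C(C)(C)C)C2=C(CO[Si](C)(C)C(C)(C)C)C(=O)O[C@@H]2[C@H]2O[C@]2(C)CCC1O[Si](CC)(CC)CC | intermediate
20 | (4R,5R,6S,8S)-8,13-bis[(tert-butyldimethylsilyl)oxy]-4,5-epoxy-1-hydroxygermacra-7(11),10(14)-dien-12,6-olide (1-epimers) | C=C1C[C@H](O[Si](C)(C)C(C)(C)C)C2=C(CO[Si](C)(C)C(C)(C)C)C(=O)O[C@@H]2[C@H]2O[C@]2(C)CCC1O | intermediate
21 | (4R,5R,6S,8S)-8,13-bis[(tert-butyldimethylsilyl)oxy]-4,5-epoxy-1-oxogermacra-7(11),10(14)-dien-12,6-olide | C=C1C[C@H](O[Si](C)(C)C(C)(C)C)C2=C(CO[Si](C)(C)C(C)(C)C)C(=O)O[C@@H]2[C@H]2O[C@]2(C)CCC1=O | intermediate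
22 | (4R,5R,6S,8S)-4,5-epoxy-8,13-dihydroxy-1-oxogermacra-7(11),10(14)-dien-12,6-olide | C=C1C[C@H](O)C2=C(CO)C(=O)O[C@@H]2[C@H]2O[C@]2(C)CCC1=O | intermediate
23 | (4R,5R,6S,8S)-13-acetoxy-4,5-epoxy-8-hydroxy-1-oxogermacra-7(11),10(14)-dien-12,6-olide | C=C1C[C@H](O)C2=C(COC(C)=O)C(=O)O[C@@H]2[C@H]2O[C@]2(C)CCC1=O | intermediate
24 | (4R,5R,6S,8S)-13-acetoxy-4,5-epoxy-1-oxo-8-[(E)-2-methylbut-2-enoyloxy]germacra-7(11),10(14)-dien-12,6-olide | C=C1C[C@H](OC(=O)/C(C)=C/C)C2=C(COC(C)=O)C(=O)O[C@@H]2[C@H]2O[C@]2(C)CCC1=O | target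

**Step count and risks**

Total: 17 steps. Longest linear sequence: 14 steps (steps 1–5, then 9–17).

Steps most likely to fail:

1. Step 12 (the proposed new method). The ynal may oligomerise instead of closing the ten-membered ring, or close in the endo mode. Nickel bound to the aldehyde may open the neighbouring epoxide by β-alkoxide elimination. The aldehyde face may be attacked with the wrong sense, and CO may saturate nickel before it inserts. Fallback: the two bonds would be made stepwise on acyclic material by known reactions and the ring closed at C1–C10 instead. The fallback sets out from bromoalkene 9 and epoxy alcohol 11. Compound 11 would be oxidised (DMP, pyridine) to epoxygeranial F1. The alkyne of 9 would be converted with Ti(OiPr)4 and c-C5H9MgCl (−78 to −30 °C) into its titanium–alkyne complex, which should add to F1 at C7; iodinolysis of the remaining C11–Ti bond should give iodo allylic alcohol F2, with chelation of titanium by the epoxide oxygen expected to favour 6S, and any C11-coupled regioisomer would be separated. Carbonylative lactonisation with Pd(PPh3)4 (cat.), CO (1 atm) and Et3N should give butenolide F3. Selective ozonolysis of the electron-rich trisubstituted alkene (O3, then PPh3) should give aldehyde F4. An intramolecular Nozaki–Hiyama–Kishi reaction (CrCl2, NiCl2 cat., DMSO, high dilution), a known way to close ten-membered carbocycles, would return to the route at alcohol 20.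

2. Step 13. The primary allylic TBS ether may be lost in competition with the TES ether, and the liberated C1 hydroxyl may attack C4 of the epoxide (5-exo closure to a tetrahydrofuran) under the mildly acidic fluoride. Fallback: the TES ether of 19 would be converted directly into the ketone with IBX in DMSO at rt, a known one-pot cleavage and oxidation of TES ethers that spares TBS ethers, so that the free γ,δ-epoxy alcohol does not accumulate. This sets out from 19 and returns to the route at enone 21.

3. Step 3. The skipped ynone may undergo prototropic shift of the C9 methylene into conjugation during oxidation, handling or the hydrogen transfer of step 4, with loss of material. Fallback: the ketone stage would be avoided by setting C8 directly. Ynal 4 and dibromide 5 would be coupled by chromium-catalysed asymmetric 2-bromoallylation (CrCl2 cat., chiral oxazoline–sulfonamide ligand, Mn powder, TMSCl), which should give silyl ether F5; mild desilylation (citric acid, MeOH) would return to the route at alcohol 8.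

Further compounds
F1 | step 12 | (2S,3R)-3-methyl-3-(4-methylpent-3-en-1-yl)oxirane-2-carbaldehyde | O=C[C@H]1O[C@]1(C)CCC=C(C)C
F2 | step 12 | iodo allylic alcohol: 9 coupled at C7 to C6 of F1 (6S carbinol), iodine on C11 cis to the C6 carbinol | C=C(Br)C[C@H](O[Si](C)(C)C(C)(C)C)/C(=C(/I)CO[Si](C)(C)C(C)(C)C)[C@H](O)[C@H]1O[C@]1(C)CCC=C(C)C
F3 | step 12 | acyclic butenolide carrying the 2-bromoallyl carbinol arm on C7, CH2OTBS on C11 and the epoxy prenyl chain on C6 | C=C(Br)C[C@H](O[Si](C)(C)C(C)(C)C)C1=C(CO[Si](C)(C)C(C)(C)C)C(=O)O[C@@H]1[C@H]1O[C@]1(C)CCC=C(C)C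
F4 | step 12 | C1 aldehyde from ozonolysis of F3 | C=C(Br)C[C@H](O[Si](C)(C)C(C)(C)C)C1=C(CO[Si](C)(C)C(C)(C)C)C(=O)O[C@@H]1[C@H]1O[C@]1(C)CCC=O
F0 | step 13 | none | none
F5 | step 3 | (4S)-6-bromo-1-[(tert-butyldimethylsilyl)oxy]-4-[(trimethylsilyl)oxy]hept-6-en-2-yne | C=C(Br)C[C@H](O[Si](C)(C)C)C#CCO[Si](C)(C)C(C)(C)C
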